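## Retrosynthetic overview
1. Succinimide, the last ring and the key C–N bond: break C16–N to give a γ-cyano N-acyl oxazolidinone. The nitrile is the latent NH2 group and the auxiliary is the leaving group.
2. C12–C13: Evans syn aldol between the C12 aldehyde and an (R)-oxazolidinone carrying a 3-cyanopropanoyl group. This sets 12S and 13R.
3. C7–OAc: the C–O bond is made with inversion (Mitsunobu, AcOH) from the axial 7α allylic alcohol, which comes from SeO2 hydroxylation of the 8(17)-alkene.
4. The alkene and the C12 carbonyl come from opening the lactone of 2α-chlorosclareolide (Weinreb amide, then dehydration). C2–Cl comes from C–H chlorination.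
5. Ring order: rings A and B are bought in (+)-sclareolide with C5, C9 and C10 already set. Lactone ring C is opened and not rebuilt. The imide ring closes in the final step.

Assumption: labdane numbering is used (C1–C10 decalin, C11–C16 side chain and imide, C17 exocyclic methylene). α means the face opposite the C10 methyl group.

## Route

Step 1
Reactants: 1 (+)-sclareolide
Product: 2 2α-chlorosclareolide
Conditions: Mn(TMP)Cl (5 mol %; TMP = tetramesitylporphyrinate), Bu4NCl (cat.), aq. NaOCl, CH2Cl2, rt
Reagents that add atoms: sodium hypochlorite, [Na+].[O-]Cl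
Why: In this manganese-porphyrin C–H chlorination (hydrogen abstraction, then chlorine rebound) the bulky catalyst reaches only the least hindered methylene C2, far from the lactone, and delivers chlorine to the equatorial α position, a moderate-yield result already known for this lactone.

Step 2
Reactants: 2 2α-chlorosclareolide
Product: 3 2α-chloro-8α-hydroxy-13,14,15,16-tetranorlabdan-12-oic acid N-methoxy-N-methylamide
Conditions: MeNH(OMe)·HCl, AlMe3, CH2Cl2, 0 °C to rt; cold dilute HCl work-up
Reagents that add atoms: N,O-dimethylhydroxylamine hydrochloride, CNOC.Cl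
Why: Weinreb aminolysis of the lactone by the aluminium amide frees the 8α tertiary alcohol and touches no stereocentre.

Step 3
Reactants: 3 hydroxy Weinreb amide
Product: 5 2α-chloro-13,14,15,16-tetranorlabd-8(17)-en-12-oic acid N-methoxy-N-methylamide, via tertiary chlorosulfite 4 (not isolated)
Conditions: SOCl2, pyridine, CH2Cl2, −78 °C
Reagents that add atoms: thionyl chloride, O=S(Cl)Cl (stays only in 4)
Why: In this chlorosulfite E2 dehydration the equatorial C8–O bond has no antiperiplanar ring hydrogen, only a C17–H, so pyridine removes a methyl proton and gives the exocyclic alkene.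

Step 4
Reactants: 5 exocyclic alkene Weinreb amide
Product: 6 2α-chloro-7α-hydroxy-13,14,15,16-tetranorlabd-8(17)-en-12-oic acid N-methoxy-N-methylamide
Conditions: SeO2 (0.5 equiv), t-BuOOH, CH2Cl2, rt
Reagents that add atoms: tert-butyl hydroperoxide, CC(C)(C)OO (oxygen relayed through selenium dioxide, O=[Se]=O)
Why: In this SeO2 allylic hydroxylation (ene reaction, then [2,3]-sigmatropic shift) the ene step takes the axial 7α hydrogen and the chair-like shift returns oxygen to the same face, giving the axial 7α alcohol with the alkene back at C8–C17.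

Step 5
Reactants: 6 7α-alcohol
Product: 8 7β-acetoxy-2α-chloro-13,14,15,16-tetranorlabd-8(17)-en-12-oic acid N-methoxy-N-methylamide, via oxyphosphonium acetate 7 (not isolated)
Conditions: PPh3, DIAD, AcOH, toluene, 0 °C to rt
Reagents that add atoms: acetic acid, CC(=O)O; triphenylphosphine, c1ccc(cc1)P(c1ccccc1)c1ccccc1 (stays only in 7)
Why: In this Mitsunobu reaction acetate displaces the axial, allylically activated oxyphosphonium group of 7 by SN2 from the β side, which forms the C7–O bond of the target and sets C7 as the equatorial 7β acetate in one operation.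

Step 6
Reactants: 8 7β-acetoxy Weinreb amide
Product: 10 7β-acetoxy-2α-chloro-13,14,15,16-tetranorlabd-8(17)-en-12-al, via aluminium hemiaminal chelate 9 (not isolated)
Conditions: i-Bu2AlH (1.1 equiv), THF, −78 °C; aq. potassium sodium tartrate
Reagents that add atoms: diisobutylaluminium hydride, CC(C)C[AlH]CC(C)C (aluminium stays only in 9; 10 keeps only the hydride)
Why: In this Weinreb amide reduction the more Lewis basic amide is reduced ahead of the hindered secondary acetate at −78 °C, and chelate 9 holds the aldehyde oxidation level until work-up.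

Step 7
Reactants: 11 3-cyanopropanoic acid; 12 (R)-4-benzyl-1,3-oxazolidin-2-one
Product: 14 (R)-4-benzyl-3-(3-cyanopropanoyl)-1,3-oxazolidin-2-one, via mixed pivalic anhydride 13 (not isolated)
Conditions: PivCl, Et3N, THF, −20 °C; then 12, LiCl, rt
Reagents that add atoms: pivaloyl chloride, CC(C)(C)C(=O)Cl (stays only in 13)
Why: In this mixed-anhydride N-acylation of the Evans auxiliary the oxazolidinone attacks the unhindered cyanopropanoyl carbonyl, and the auxiliary stereocentre is untouched.

Step 8
Reactants: 10 7β-acetoxy aldehyde; 14 cyanopropanoyl oxazolidinone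
Product: 17 12S,13R syn-aldol adduct, via Z-boron enolate 15 (not isolated), via boron aldolate 16 (not isolated)
Conditions: 14, Bu2BOTf, Et3N, CH2Cl2, −78 to 0 °C; 10, −78 to 0 °C; pH 7 buffer, MeOH, 30% H2O2, 0 °C
Reagents that add atoms: dibutylboron triflate, CCCCB(CCCC)OS(=O)(=O)C(F)(F)F (boron stays only in 15 and 16)
Why: In this Evans syn aldol the Z-enolate 15 reacts through a Zimmerman–Traxler chair on the face left open by the benzyl group of the R auxiliary, which sets 12S and 13R under reagent control while acetate, chloride, alkene and nitrile are inert.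

Step 9
Reactants: 17 syn-aldol adduct
Product: 19 haterumaimide N, via primary carboxamide 18 (not isolated)
Conditions: [PtH(PMe2OH)(PMe2O)2H] (5 mol %), THF–H2O 4:1, 60 °C; then NaHCO3 (0.5 equiv), rt
Reagents that add atoms: water, O
Why: Proposed new method: a hydration-triggered, auxiliary-expelling imide closure. The neutral divalent platinum hydride–phosphinito complex binds the unhindered nitrile and delivers its P–OH oxygen intramolecularly, giving carboxamide 18 without acid or strong base. The new NH2 group then sits 1,4 to the activated exocyclic N-acyl carbonyl, so 5-exo-trig attack, helped by the bicarbonate buffer, forms the C16–N bond, closes the succinimide and expels oxazolidinone 12. Attack on the ring carbamate carbonyl would need a seven-membered transition state. At pH 7–8 the acetate, chloride, alkene, free C12–OH and C13 centre are untouched, and back-attack of C12–OH on the imide would need a strained bicyclo[2.2.1] tetrahedral intermediate. The closest known reaction types are Ghaffar–Parkins nitrile hydration and base-induced aspartimide formation in peptides; to my knowledge, combining them with release of an Evans auxiliary has not been described.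

## Compound list
1 | (+)-sclareolide, (3aR,5aS,9aS,9bR)-3a,6,6,9a-tetramethyldecahydronaphtho[2,1-b]furan-2(1H)-one | C[C@@]12CC[C@H]3C(C)(C)CCC[C@]3(C)[C@H]1CC(=O)O2 | starting material
2 | 2α-chlorosclareolide (equatorial Cl at C2) | C[C@@]12CC[C@H]3C(C)(C)C[C@H](Cl)C[C@]3(C)[C@H]1CC(=O)O2 | intermediate
3 | 2α-chloro-8α-hydroxy-13,14,15,16-tetranorlabdan-12-oic acid N-methoxy-N-methylamide (8β-methyl, 9β side chain) | C[C@@]1(O)CC[C@H]2C(C)(C)C[C@H](Cl)C[C@]2(C)[C@H]1CC(=O)N(C)OC | intermediate
4 | 8α-chlorosulfite of 3 (not isolated) | C[C@@]1(OS(=O)Cl)CC[C@H]2C(C)(C)C[C@H](Cl)C[C@]2(C)[C@H]1CC(=O)N(C)OC | intermediate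
5 | 2α-chloro-13,14,15,16-tetranorlabd-8(17)-en-12-oic acid N-methoxy-N-methylamide | C=C1CC[C@H]2C(C)(C)C[C@H](Cl)C[C@]2(C)[C@H]1CC(=O)N(C)OC | intermediate
6 | 7α-hydroxy derivative of 5 (axial OH) | C=C1[C@H](O)C[C@H]2C(C)(C)C[C@H](Cl)C[C@]2(C)[C@H]1CC(=O)N(C)OC | intermediate
7 | 7α-(triphenylphosphonio)oxy derivative of 5, acetate salt (not isolated) | C=C1[C@H](O[P+](c3ccccc3)(c3ccccc3)c3ccccc3)C[C@H]2C(C)(C)C[C@H](Cl)C[C@]2(C)[C@H]1CC(=O)N(C)OC.CC(=O)[O-] | intermediate
8 | 7β-acetoxy derivative of 5 (equatorial OAc) | C=C1[C@@H](OC(C)=O)C[C@H]2C(C)(C)C[C@H](Cl)C[C@]2(C)[C@H]1CC(=O)N(C)OC | intermediate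
9 | O-diisobutylaluminium N-methoxy-N-methyl hemiaminal of 10 (not isolated) | C=C1[C@@H](OC(C)=O)C[C@H]2C(C)(C)C[C@H](Cl)C[C@]2(C)[C@H]1CC(O[Al](CC(C)C)CC(C)C)N(C)OC | intermediate
10 | 7β-acetoxy-2α-chloro-13,14,15,16-tetranorlabd-8(17)-en-12-al | C=C1[C@@H](OC(C)=O)C[C@H]2C(C)(C)C[C@H](Cl)C[C@]2(C)[C@H]1CC=O | intermediate
11 | 3-cyanopropanoic acid | N#CCCC(=O)O | starting material
12 | (R)-4-benzyl-1,3-oxazolidin-2-one | O=C1N[C@H](Cc2ccccc2)CO1 | starting material
13 | 3-cyanopropanoic pivalic anhydride (not isolated) | N#CCCC(=O)OC(=O)C(C)(C)C | intermediate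
14 | (R)-4-benzyl-3-(3-cyanopropanoyl)-1,3-oxazolidin-2-one | N#CCCC(=O)N1C(=O)OC[C@H]1Cc1ccccc1 | intermediate
15 | Z-dibutylboron enolate of 14 (not isolated) | CCCCB(CCCC)O/C(=C\CC#N)N1C(=O)OC[C@H]1Cc1ccccc1 | intermediate
16 | O-dibutylboron aldolate of 17 (not isolated) | C=C1[C@@H](OC(C)=O)C[C@H]2C(C)(C)C[C@H](Cl)C[C@]2(C)[C@H]1C[C@H](OB(CCCC)CCCC)[C@@H](CC#N)C(=O)N1C(=O)OC[C@H]1Cc1ccccc1 | intermediate
17 | (R)-4-benzyl-3-[(2R,3S)-2-(cyanomethyl)-3-hydroxy-4-(7β-acetoxy-2α-chloro-drim-8(12)-en-11-yl-type decalin at C9)butanoyl]oxazolidin-2-one, the 12S,13R syn adduct | C=C1[C@@H](OC(C)=O)C[C@H]2C(C)(C)C[C@H](Cl)C[C@]2(C)[C@H]1C[C@H](O)[C@@H](CC#N)C(=O)N1C(=O)OC[C@H]1Cc1ccccc1 | intermediate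
18 | primary carboxamide from 17 (CH2CN becomes CH2CONH2; not isolated) | C=C1[C@@H](OC(C)=O)C[C@H]2C(C)(C)C[C@H](Cl)C[C@]2(C)[C@H]1C[C@H](O)[C@@H](CC(N)=O)C(=O)N1C(=O)OC[C@H]1Cc1ccccc1 | intermediate
19 | haterumaimide N (2α-Cl, 7β-OAc, 12S-OH, 13R succinimide) | C=C1[C@@H](OC(C)=O)C[C@H]2C(C)(C)C[C@H](Cl)C[C@]2(C)[C@H]1C[C@H](O)[C@H]1CC(=O)NC1=O | target

## Step count and risks
Total step count: 9. Longest linear sequence: 8 (steps 1–6, 8 and 9, starting from 1).

**Step 9 (the new step).**
- Risks: C12–OH may add to the platinum-bound nitrile, giving a cyclic imidate and then lactone plus ammonia. The amide oxygen may attack instead of nitrogen, giving an isoimide that hydrolyses. The closure may also be slow.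
- Fallback, from 10 back to 19: the imide ring is bought instead of built.
  - Succinimide is deprotonated twice with LiN(i-Pr)2 (2.1 equiv, THF, −78 to 0 °C) to N,C-dilithiosuccinimide F1.
  - Aldehyde 10 is added at −78 °C, and the resulting dilithium aldolate F2 is quenched with AcOH to give 19 in the same flask.
  - This is a plain imide-dianion aldol addition without an auxiliary, so 19 must be separated from its C12/C13 diastereomers by HPLC. Steps 7 and 8 are no longer needed.

**Step 5 (Mitsunobu inversion).**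
- Risks: SN2′ attack at C17 would give the primary allylic acetate. E2 loss of the axial 6β hydrogen would give the 6,8(17)-diene.
- Fallback, from 6 back to 8: C7 is set by hydride delivery instead of substitution.
  - Dess–Martin periodinane (CH2Cl2, rt) gives the α-methylene ketone F3.
  - Luche reduction (NaBH4, CeCl3·7H2O, MeOH, −78 °C) adds hydride axially from the α face to give the equatorial 7β-alcohol F4.
  - Ac2O, pyridine and DMAP then give 8.

**Step 6 (amide reduction next to an acetate).**
- Risk: partial reductive loss of the acetate.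
- Fallback, from 6 back to 10: the reduction is done before the acetate exists.
  - Alcohol 6 is treated with i-Bu2AlH (2.3 equiv, THF, −78 °C), which forms the bis(diisobutylaluminium) hemiaminal F5.
  - Tartrate work-up gives the 7α-hydroxy aldehyde F6. No lactol can form, because the 7α oxygen and the 9β chain are trans.
  - PPh3, DIAD and AcOH then convert F6, through its oxyphosphonium acetate F7, into 10.

## Further compounds
F1 | step 9 | N,C-dilithiosuccinimide | [Li+].[Li+].O=C1C[CH-]C(=O)[N-]1
F2 | step 9 | dilithium aldolate of 19 | C=C1[C@@H](OC(C)=O)C[C@H]2C(C)(C)C[C@H](Cl)C[C@]2(C)[C@H]1C[C@H]([O-])[C@H]1CC(=O)[N-]C1=O.[Li+].[Li+]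
F3 | step 5 | 2α-chloro-7-oxo-13,14,15,16-tetranorlabd-8(17)-en-12-oic acid N-methoxy-N-methylamide | C=C1C(=O)C[C@H]2C(C)(C)C[C@H](Cl)C[C@]2(C)[C@H]1CC(=O)N(C)OC
F4 | step 5 | 2α-chloro-7β-hydroxy-13,14,15,16-tetranorlabd-8(17)-en-12-oic acid N-methoxy-N-methylamide | C=C1[C@@H](O)C[C@H]2C(C)(C)C[C@H](Cl)C[C@]2(C)[C@H]1CC(=O)N(C)OC
F5 | step 6 | 7α-O,12-O-bis(diisobutylaluminium) hemiaminal from 6 | C=C1[C@H](O[Al](CC(C)C)CC(C)C)C[C@H]2C(C)(C)C[C@H](Cl)C[C@]2(C)[C@H]1CC(O[Al](CC(C)C)CC(C)C)N(C)OC
F6 | step 6 | 2α-chloro-7α-hydroxy-13,14,15,16-tetranorlabd-8(17)-en-12-al | C=C1[C@H](O)C[C@H]2C(C)(C)C[C@H](Cl)C[C@]2(C)[C@H]1CC=O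
F7 | step 6 | 7α-(triphenylphosphonio)oxy aldehyde, acetate salt | C=C1[C@H](O[P+](c3ccccc3)(c3ccccc3)c3ccccc3)C[C@H]2C(C)(C)C[C@H](Cl)C[C@]2(C)[C@H]1CC=O.CC(=O)[O-]
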